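**Retrosynthetic overview**

1. Feature: in ring B (C1' ether carbon, C2' CHO, C3' OH, C4' Cl, C5' CH3, C6' CO2H) the oxygen-bearing carbons C1' and C3' are meta with C2' between them, and the carboxyl carbon C6' is para to the C3' hydroxyl. A vinylketene–ynol ether benzannulation gives exactly this pattern, so ring B is built on the ether oxygen of a finished ring A (C1 CO2Me, C2 OH, C3 CH3, C4 OH, C5 O-aryl, C6 CH3).
2. Target 25 ⇐ acidolysis of two MOM ethers and the tert-butyl ester; CHO from CH2OSi; Cl placed on C4', the one free ring carbon of phenol 21.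
3. 21 ⇐ key disconnection of C2'–C3', C1'–C6' and C3'–C4': aryloxyalkyne 12 plus ketene 17, released from diazo ketoester 16.
4. 12 ⇐ ring A phenol 5 + trichloroethylene, then formaldehyde and silylation (the ether oxygen is bonded to an sp carbon, so no hindered O-arylation is needed). 5 ⇐ commercial resorcylate 1 by bromination, MOM protection, borylation and oxidation. 16 ⇐ tert-butyl diazoacetate + methacrolein.
5. Ring order: ring A is bought; ring B is the only ring formed (step 10).

Key step: step 10

Remark on the chemistry: the target has no stereocentre. Compounds 15 and 18 are racemic and their centres are removed on the way. The diazo ketoester is made from tert-butyl diazoacetate and methacrolein so that no base-sensitive enone β-ketoester has to be handled.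

**Route**

Step 1
Reactants: 1 methyl 2,4-dihydroxy-3,6-dimethylbenzoate
Product: 2 methyl 5-bromo-2,4-dihydroxy-3,6-dimethylbenzoate
Conditions: NBS, MeCN, 0 °C
Reagents that add atoms: N-bromosuccinimide, O=C1CCC(=O)N1Br
Why: Electrophilic aromatic bromination can only occur at C5, the single unsubstituted ring carbon, which is ortho to the C4 hydroxyl and para to the C2 hydroxyl.

Step 2
Reactants: 2 methyl 5-bromo-2,4-dihydroxy-3,6-dimethylbenzoate
Product: 3 methyl 5-bromo-2,4-bis(methoxymethoxy)-3,6-dimethylbenzoate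
Conditions: NaH, MOMCl, DMF, 0 °C → rt
Reagents that add atoms: chloromethyl methyl ether, COCCl
Why: Williamson-type O-alkylation of both sodium phenoxides should proceed, since NaH also deprotonates the hydrogen-bonded C2 hydroxyl next to the ester.

Step 3
Reactants: 3 methyl 5-bromo-2,4-bis(methoxymethoxy)-3,6-dimethylbenzoate
Product: 4 methyl 2,4-bis(methoxymethoxy)-3,6-dimethyl-5-(4,4,5,5-tetramethyl-1,3,2-dioxaborolan-2-yl)benzoate
Conditions: B2pin2, Pd(OAc)2 (cat.), SPhos, KOAc, 1,4-dioxane, 100 °C
Reagents that add atoms: bis(pinacolato)diboron, CC1(C)OB(OC1(C)C)B1OC(C)(C)C(C)(C)O1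
Why: Miyaura borylation with a bulky, electron-rich biarylphosphine is the established way to borylate di-ortho-substituted aryl bromides, and it tolerates the ester that an organolithium route would endanger.

Step 4
Reactants: 4 methyl 2,4-bis(methoxymethoxy)-3,6-dimethyl-5-(4,4,5,5-tetramethyl-1,3,2-dioxaborolan-2-yl)benzoate
Product: 5 methyl 5-hydroxy-2,4-bis(methoxymethoxy)-3,6-dimethylbenzoate
Conditions: 30% aq H2O2, aq NaOH, THF, 0 °C
Reagents that add atoms: hydrogen peroxide, OO
Why: Oxidation of the arylboronate by hydroperoxide (1,2-shift of the aryl group from boron to oxygen) should give the phenol, and the di-ortho-substituted methyl ester should resist the brief cold base.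

Step 5
Reactants: 5 methyl 5-hydroxy-2,4-bis(methoxymethoxy)-3,6-dimethylbenzoate; 6 trichloroethylene
Product: 8 methyl 5-{[(E)-1,2-dichloroethenyl]oxy}-2,4-bis(methoxymethoxy)-3,6-dimethylbenzoate, via dichloroacetylene 7 (not isolated)
Conditions: K2CO3, DMF, 70 °C
Reagents that add atoms: none
Why: Base-induced dehydrochlorination of trichloroethylene and anti addition of the phenol to the resulting dichloroacetylene (vinylic substitution by elimination–addition) should give the E ether, and this addition to a linear sp carbon tolerates the two ortho substituents of 5.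

Step 6
Reactants: 8 methyl 5-{[(E)-1,2-dichloroethenyl]oxy}-2,4-bis(methoxymethoxy)-3,6-dimethylbenzoate
Product: 11 methyl 5-[(3-hydroxyprop-1-yn-1-yl)oxy]-2,4-bis(methoxymethoxy)-3,6-dimethylbenzoate, via chloroethynyl ether 9 (not isolated), via lithium acetylide 10 (not isolated)
Conditions: n-BuLi (2.1 equiv), THF, –78 °C; (CH2O)n, –78 °C → rt; then H2O
Reagents that add atoms: formaldehyde (as paraformaldehyde), C=O
Why: This is the standard ynol ether synthesis from a 1,2-dichlorovinyl ether (dehydrochlorination, then chlorine–lithium exchange and 1,2-addition of the acetylide to formaldehyde), and both organolithium events should be faster at –78 °C than attack on the di-ortho-substituted ester.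

Step 7
Reactants: 11 methyl 5-[(3-hydroxyprop-1-yn-1-yl)oxy]-2,4-bis(methoxymethoxy)-3,6-dimethylbenzoate
Product: 12 methyl 5-{[3-(tert-butyldimethylsilyloxy)prop-1-yn-1-yl]oxy}-2,4-bis(methoxymethoxy)-3,6-dimethylbenzoate
Conditions: TBSCl, imidazole, DMF, 0 °C → rt
Reagents that add atoms: tert-butyldimethylsilyl chloride, CC(C)(C)[Si](C)(C)Cl
Why: Imidazole-mediated silylation of the primary alcohol proceeds under basic conditions that the acid-sensitive ynol ether tolerates, and it removes the hydroxyl that would otherwise add to the ketene.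

Step 8
Reactants: 13 tert-butyl diazoacetate; 14 methacrolein
Product: 15 tert-butyl 2-diazo-3-hydroxy-4-methylpent-4-enoate (racemic)
Conditions: DBU (0.2 equiv), MeCN, rt
Reagents that add atoms: none
Why: Base-catalysed aldol-type 1,2-addition of the diazoacetate carbon to the aldehyde is a standard entry to 2-diazo-3-hydroxy esters, and the new carbinol centre is racemic and is removed in step 9.

Step 9
Reactants: 15 tert-butyl 2-diazo-3-hydroxy-4-methylpent-4-enoate (racemic)
Product: 16 tert-butyl 2-diazo-4-methyl-3-oxopent-4-enoate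
Conditions: IBX, DMSO, rt
Reagents that add atoms: none
Why: IBX oxidation of the allylic carbinol to the ketone is well tolerated by acceptor-substituted diazo groups, and the product has no enolizable position.

Step 10
Reactants: 12 methyl 5-{[3-(tert-butyldimethylsilyloxy)prop-1-yn-1-yl]oxy}-2,4-bis(methoxymethoxy)-3,6-dimethylbenzoate; 16 tert-butyl 2-diazo-4-methyl-3-oxopent-4-enoate
Product: 21 tert-butyl 3-{[(tert-butyldimethylsilyl)oxy]methyl}-4-hydroxy-2-[5-(methoxycarbonyl)-2,4-bis(methoxymethoxy)-3,6-dimethylphenoxy]-6-methylbenzoate, via ketene 17 (not isolated), via cyclobutenone 18 (not isolated), via dienylketene 19 (not isolated), via cyclohexadienone 20 (not isolated)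
Conditions: 16 (1.5 equiv, slow addition), hν (Pyrex-filtered medium-pressure Hg lamp), degassed ClCH2CH2Cl, 25 °C until 16 is consumed; then 80 °C
Reagents that add atoms: none
Why: Proposed new method: light expels N2 from 16 and the isopropenyl group migrates to the carbene carbon (Wolff rearrangement) to give ketene 17, whose carbonyl carbon is attacked by the CH2OSi-bearing carbon of ynol ether 12, and collapse of the zwitterion gives cyclobutenone 18 with the C2'–C3' and C1'–C6' bonds in place. On heating, reversible conrotatory 4-electron opening of 18 gives dienylketene 19, and the isomer with the isopropenyl group cis to the ketene closes ring B by a disrotatory 6-electron electrocyclization that forms C3'–C4', after which 20 tautomerizes to phenol 21. The closest known reaction is the Danheiser benzannulation of vinylketenes, made by photochemical Wolff rearrangement of unsaturated diazo ketones, with alkoxy- and silyloxyalkynes; an ester on the ketene carbon and an aryl group on the ynol ether oxygen have not been shown. No stereocentre is set, since the quaternary carbon of racemic 18 ends as the sp2 carbon C6'. The step needs regioselectivity in the [2+2] event, secured by the polarity of the partners (nucleophilic beta carbon of the ynol ether, electrophilic ketene carbonyl carbon), and closure of the zwitterion at carbon and not at the ester oxygen, which the weakly basic and shielded tert-butyl ester carbonyl should favour. The unproductive geometric isomer of 19 can return to 18, so aromatization drains the equilibrium.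

Step 11
Reactants: 21 tert-butyl 3-{[(tert-butyldimethylsilyl)oxy]methyl}-4-hydroxy-2-[5-(methoxycarbonyl)-2,4-bis(methoxymethoxy)-3,6-dimethylphenoxy]-6-methylbenzoate
Product: 22 tert-butyl 3-{[(tert-butyldimethylsilyl)oxy]methyl}-5-chloro-4-hydroxy-2-[5-(methoxycarbonyl)-2,4-bis(methoxymethoxy)-3,6-dimethylphenoxy]-6-methylbenzoate
Conditions: NCS, MeCN, rt
Reagents that add atoms: N-chlorosuccinimide, O=C1CCC(=O)N1Cl
Why: Electrophilic aromatic chlorination can only take place at C4', which is ortho to the free phenol and the single unsubstituted carbon in either ring.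

Step 12
Reactants: 22 tert-butyl 3-{[(tert-butyldimethylsilyl)oxy]methyl}-5-chloro-4-hydroxy-2-[5-(methoxycarbonyl)-2,4-bis(methoxymethoxy)-3,6-dimethylphenoxy]-6-methylbenzoate
Product: 23 tert-butyl 5-chloro-4-hydroxy-3-(hydroxymethyl)-2-[5-(methoxycarbonyl)-2,4-bis(methoxymethoxy)-3,6-dimethylphenoxy]-6-methylbenzoate
Conditions: TBAF, AcOH, THF, 0 °C → rt
Reagents that add atoms: none
Why: Fluoride-mediated desilylation, buffered with acetic acid, should free the benzylic alcohol without touching the MOM ethers or either ester.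

Step 13
Reactants: 23 tert-butyl 5-chloro-4-hydroxy-3-(hydroxymethyl)-2-[5-(methoxycarbonyl)-2,4-bis(methoxymethoxy)-3,6-dimethylphenoxy]-6-methylbenzoate
Product: 24 tert-butyl 5-chloro-3-formyl-4-hydroxy-2-[5-(methoxycarbonyl)-2,4-bis(methoxymethoxy)-3,6-dimethylphenoxy]-6-methylbenzoate
Conditions: activated MnO2, CH2Cl2, rt
Reagents that add atoms: none
Why: MnO2 oxidation is selective for the benzylic alcohol, stops at the aldehyde and leaves the free phenol intact, and the resulting salicylaldehyde is stabilized by its internal hydrogen bond.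

Step 14
Reactants: 24 tert-butyl 5-chloro-3-formyl-4-hydroxy-2-[5-(methoxycarbonyl)-2,4-bis(methoxymethoxy)-3,6-dimethylphenoxy]-6-methylbenzoate
Product: 25 5-chloro-2-[2,4-dihydroxy-5-(methoxycarbonyl)-3,6-dimethylphenoxy]-3-formyl-4-hydroxy-6-methylbenzoic acid (CNP0210944.0)
Conditions: TFA, CH2Cl2, H2O (trace), 0 °C → rt
Reagents that add atoms: none
Why: Acidolysis cleaves the tert-butyl ester through the tert-butyl cation and hydrolyses both MOM acetals, while the methyl ester survives and the fully substituted rings offer no site for the released formaldehyde.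

**Compound list**

1 | methyl 2,4-dihydroxy-3,6-dimethylbenzoate | COC(=O)c1c(C)cc(O)c(C)c1O | starting material
2 | methyl 5-bromo-2,4-dihydroxy-3,6-dimethylbenzoate | COC(=O)c1c(C)c(Br)c(O)c(C)c1O | intermediate
3 | methyl 5-bromo-2,4-bis(methoxymethoxy)-3,6-dimethylbenzoate | COC(=O)c1c(C)c(Br)c(OCOC)c(C)c1OCOC | intermediate
4 | methyl 2,4-bis(methoxymethoxy)-3,6-dimethyl-5-(4,4,5,5-tetramethyl-1,3,2-dioxaborolan-2-yl)benzoate | COC(=O)c1c(C)c(B2OC(C)(C)C(C)(C)O2)c(OCOC)c(C)c1OCOC | intermediate
5 | methyl 5-hydroxy-2,4-bis(methoxymethoxy)-3,6-dimethylbenzoate | COC(=O)c1c(C)c(O)c(OCOC)c(C)c1OCOC | intermediate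
6 | trichloroethylene | ClC=C(Cl)Cl | starting material
7 | dichloroacetylene | ClC#CCl | intermediate (not isolated)
8 | methyl 5-{[(E)-1,2-dichloroethenyl]oxy}-2,4-bis(methoxymethoxy)-3,6-dimethylbenzoate | COC(=O)c1c(C)c(O/C(Cl)=C\Cl)c(OCOC)c(C)c1OCOC | intermediate
9 | methyl 5-[(chloroethynyl)oxy]-2,4-bis(methoxymethoxy)-3,6-dimethylbenzoate | COC(=O)c1c(C)c(OC#CCl)c(OCOC)c(C)c1OCOC | intermediate (not isolated)
10 | methyl 5-[(lithioethynyl)oxy]-2,4-bis(methoxymethoxy)-3,6-dimethylbenzoate | COC(=O)c1c(C)c(OC#C[Li])c(OCOC)c(C)c1OCOC | intermediate (not isolated)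
11 | methyl 5-[(3-hydroxyprop-1-yn-1-yl)oxy]-2,4-bis(methoxymethoxy)-3,6-dimethylbenzoate | COC(=O)c1c(C)c(OC#CCO)c(OCOC)c(C)c1OCOC | intermediate
12 | methyl 5-{[3-(tert-butyldimethylsilyloxy)prop-1-yn-1-yl]oxy}-2,4-bis(methoxymethoxy)-3,6-dimethylbenzoate | COC(=O)c1c(C)c(OC#CCO[Si](C)(C)C(C)(C)C)c(OCOC)c(C)c1OCOC | intermediate
13 | tert-butyl diazoacetate | CC(C)(C)OC(=O)C=[N+]=[N-] | starting material
14 | methacrolein | CC(=C)C=O | starting material
15 | tert-butyl 2-diazo-3-hydroxy-4-methylpent-4-enoate (racemic) | CC(=C)C(O)C(=[N+]=[N-])C(=O)OC(C)(C)C | intermediate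
16 | tert-butyl 2-diazo-4-methyl-3-oxopent-4-enoate | CC(=C)C(=O)C(=[N+]=[N-])C(=O)OC(C)(C)C | intermediate
17 | tert-butyl 3-methyl-2-(oxomethylidene)but-3-enoate, the (tert-butoxycarbonyl)(isopropenyl)ketene | CC(=C)C(=C=O)C(=O)OC(C)(C)C | intermediate (not isolated)
18 | tert-butyl 2-[5-(methoxycarbonyl)-2,4-bis(methoxymethoxy)-3,6-dimethylphenoxy]-3-{[(tert-butyldimethylsilyl)oxy]methyl}-4-oxo-1-(prop-1-en-2-yl)cyclobut-2-ene-1-carboxylate (racemic) | COC(=O)c1c(C)c(OC2=C(CO[Si](C)(C)C(C)(C)C)C(=O)C2(C(C)=C)C(=O)OC(C)(C)C)c(OCOC)c(C)c1OCOC | intermediate (not isolated)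
19 | (Z)-dienylketene: tert-butyl 3-aryloxy-4-{[(tert-butyldimethylsilyl)oxy]methyl}-5-oxo-2-(prop-1-en-2-yl)penta-2,4-dienoate, aryl = ring A as in 12, isopropenyl cis to the ketene carbon | COC(=O)c1c(C)c(O/C(C(CO[Si](C)(C)C(C)(C)C)=C=O)=C(/C(C)=C)C(=O)OC(C)(C)C)c(OCOC)c(C)c1OCOC | intermediate (not isolated)
20 | cyclohexa-2,4-dienone tautomer of 21 (C3' carbonyl, C4' CH2) | COC(=O)c1c(C)c(OC2=C(CO[Si](C)(C)C(C)(C)C)C(=O)CC(C)=C2C(=O)OC(C)(C)C)c(OCOC)c(C)c1OCOC | intermediate (not isolated)
21 | tert-butyl 3-{[(tert-butyldimethylsilyl)oxy]methyl}-4-hydroxy-2-[5-(methoxycarbonyl)-2,4-bis(methoxymethoxy)-3,6-dimethylphenoxy]-6-methylbenzoate | COC(=O)c1c(C)c(Oc2c(CO[Si](C)(C)C(C)(C)C)c(O)cc(C)c2C(=O)OC(C)(C)C)c(OCOC)c(C)c1OCOC | intermediate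
22 | tert-butyl 3-{[(tert-butyldimethylsilyl)oxy]methyl}-5-chloro-4-hydroxy-2-[5-(methoxycarbonyl)-2,4-bis(methoxymethoxy)-3,6-dimethylphenoxy]-6-methylbenzoate | COC(=O)c1c(C)c(Oc2c(CO[Si](C)(C)C(C)(C)C)c(O)c(Cl)c(C)c2C(=O)OC(C)(C)C)c(OCOC)c(C)c1OCOC | intermediate
23 | tert-butyl 5-chloro-4-hydroxy-3-(hydroxymethyl)-2-[5-(methoxycarbonyl)-2,4-bis(methoxymethoxy)-3,6-dimethylphenoxy]-6-methylbenzoate | COC(=O)c1c(C)c(Oc2c(CO)c(O)c(Cl)c(C)c2C(=O)OC(C)(C)C)c(OCOC)c(C)c1OCOC | intermediate
24 | tert-butyl 5-chloro-3-formyl-4-hydroxy-2-[5-(methoxycarbonyl)-2,4-bis(methoxymethoxy)-3,6-dimethylphenoxy]-6-methylbenzoate | COC(=O)c1c(C)c(Oc2c(C=O)c(O)c(Cl)c(C)c2C(=O)OC(C)(C)C)c(OCOC)c(C)c1OCOC | intermediate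
25 | 5-chloro-2-[2,4-dihydroxy-5-(methoxycarbonyl)-3,6-dimethylphenoxy]-3-formyl-4-hydroxy-6-methylbenzoic acid (CNP0210944.0) | COC(=O)c1c(C)c(Oc2c(C=O)c(O)c(Cl)c(C)c2C(=O)O)c(O)c(C)c1O | target

**Step count**

Total: 14 steps. Longest linear sequence: 12 steps (steps 1–7, then 10–14); steps 8 and 9 form the short convergent arm.

**Steps most likely to fail**

Step 10 (proposed new method). Three processes could divert it:
- the zwitterion from ketene and ynol ether may close through the ester oxygen to a 4-pyranone instead of through carbon;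
- ketene self-condensation, or acylation of the newly formed phenol by residual ketene, may outrun the [2+2] event with the only moderately nucleophilic aryloxyalkyne;
- ring opening of 18 with the ester turned inward may stall the cascade.

The fallback uses only the established pairing of an ester-free vinylketene with an ynol ether and adds the carboxyl carbon afterwards. It sets out from 12 and comes back at 22. 3-Methylbut-3-en-2-one would be trifluoroacetylated (LiN(SiMe3)2, CF3CO2CH2CF3, THF, –78 °C) to 1,1,1-trifluoro-5-methylhex-5-ene-2,4-dione F1, used crude in a detrifluoroacetylative diazo transfer (MsN3, Et3N, H2O, MeCN) to give 1-diazo-3-methylbut-3-en-2-one F2. Irradiation of F2 with 12 and heating at 80 °C, as in step 10, should give tert-butyldimethylsilyl-protected methyl 5-[2-(hydroxymethyl)-3-hydroxy-5-methylphenoxy]-2,4-bis(methoxymethoxy)-3,6-dimethylbenzoate F3, with hydrogen at C4' and C6'. Ortho-directed chlorination (NCS, catalytic diisopropylammonium chloride, toluene, 0 °C) should go to C4', the less hindered carbon beside the hydroxyl, to give the C4' chloride F4. NIS in MeCN should then iodinate C6', the last free carbon and para to the hydroxyl, to give the C6' iodide F5. Hydroxycarbonylation (Pd(OAc)2, Xantphos, CO, KOAc, H2O, DMF, 80 °C) should convert the iodide, and not the chloride, into the C6' carboxylic acid F6. N,N-Dimethylformamide di-tert-butyl acetal (toluene, 80 °C) should esterify the acid selectively and return to the route at 22.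

Step 6. n-BuLi may add to the ring A methyl ester or lithiate the C6 methyl group in competition with elimination and chlorine–lithium exchange, and the propargylic ynol ether may hydrate on work-up. The fallback avoids organolithium reagents and the free propargylic alcohol. It sets out from 5 and comes back at 12. (tert-Butyldimethylsilyloxy)acetaldehyde would be converted by dibromo-olefination (CBr4, PPh3, CH2Cl2, 0 °C) into tert-butyl[(3,3-dibromoprop-2-en-1-yl)oxy]dimethylsilane F7. Copper-catalysed vinylation of phenol 5 with F7 (CuI, 2,2'-bipyridine, K3PO4, toluene, 110 °C) should replace the bromine trans to the chain and give the (Z)-1-bromoenol ether F8. Anti elimination of HBr with t-BuOK (1,4-dioxane, rt) should then give 12.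

Step 3. Oxidative addition to the di-ortho-substituted, electron-rich bromide may be slow and protodebromination may take over. The fallback introduces the C5 oxygen by a Dakin-type sequence. It sets out from 1 and comes back at 5. Rieche formylation of 1 (Cl2CHOMe, TiCl4, CH2Cl2, 0 °C) at C5 should give methyl 5-formyl-2,4-dihydroxy-3,6-dimethylbenzoate F9. NaH and MOMCl in DMF should give methyl 5-formyl-2,4-bis(methoxymethoxy)-3,6-dimethylbenzoate F10. Baeyer–Villiger oxidation (mCPBA, NaHCO3, CH2Cl2), with migration of the electron-rich aryl group, should give methyl 5-(formyloxy)-2,4-bis(methoxymethoxy)-3,6-dimethylbenzoate F11. Methanolysis (K2CO3, MeOH, rt) should then give 5.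

**Further compounds**

F1 | step 10 | 1,1,1-trifluoro-5-methylhex-5-ene-2,4-dione | CC(=C)C(=O)CC(=O)C(F)(F)F
F2 | step 10 | 1-diazo-3-methylbut-3-en-2-one | CC(=C)C(=O)C=[N+]=[N-]
F3 | step 10 | methyl 5-(2-{[(tert-butyldimethylsilyl)oxy]methyl}-3-hydroxy-5-methylphenoxy)-2,4-bis(methoxymethoxy)-3,6-dimethylbenzoate | COC(=O)c1c(C)c(Oc2c(CO[Si](C)(C)C(C)(C)C)c(O)cc(C)c2)c(OCOC)c(C)c1OCOC
F4 | step 10 | methyl 5-(2-{[(tert-butyldimethylsilyl)oxy]methyl}-4-chloro-3-hydroxy-5-methylphenoxy)-2,4-bis(methoxymethoxy)-3,6-dimethylbenzoate | COC(=O)c1c(C)c(Oc2c(CO[Si](C)(C)C(C)(C)C)c(O)c(Cl)c(C)c2)c(OCOC)c(C)c1OCOC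
F5 | step 10 | methyl 5-(2-{[(tert-butyldimethylsilyl)oxy]methyl}-4-chloro-3-hydroxy-6-iodo-5-methylphenoxy)-2,4-bis(methoxymethoxy)-3,6-dimethylbenzoate | COC(=O)c1c(C)c(Oc2c(CO[Si](C)(C)C(C)(C)C)c(O)c(Cl)c(C)c2I)c(OCOC)c(C)c1OCOC
F6 | step 10 | 3-{[(tert-butyldimethylsilyl)oxy]methyl}-5-chloro-4-hydroxy-2-[5-(methoxycarbonyl)-2,4-bis(methoxymethoxy)-3,6-dimethylphenoxy]-6-methylbenzoic acid | COC(=O)c1c(C)c(Oc2c(CO[Si](C)(C)C(C)(C)C)c(O)c(Cl)c(C)c2C(=O)O)c(OCOC)c(C)c1OCOC
F7 | step 6 | tert-butyl[(3,3-dibromoprop-2-en-1-yl)oxy]dimethylsilane | BrC(Br)=CCO[Si](C)(C)C(C)(C)C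
F8 | step 6 | methyl 5-{[(Z)-1-bromo-3-(tert-butyldimethylsilyloxy)prop-1-en-1-yl]oxy}-2,4-bis(methoxymethoxy)-3,6-dimethylbenzoate | COC(=O)c1c(C)c(O/C(Br)=C/CO[Si](C)(C)C(C)(C)C)c(OCOC)c(C)c1OCOC
F9 | step 3 | methyl 5-formyl-2,4-dihydroxy-3,6-dimethylbenzoate | COC(=O)c1c(C)c(C=O)c(O)c(C)c1O
F10 | step 3 | methyl 5-formyl-2,4-bis(methoxymethoxy)-3,6-dimethylbenzoate | COC(=O)c1c(C)c(C=O)c(OCOC)c(C)c1OCOC
F11 | step 3 | methyl 5-(formyloxy)-2,4-bis(methoxymethoxy)-3,6-dimethylbenzoate | COC(=O)c1c(C)c(OC=O)c(OCOC)c(C)c1OCOC
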